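Without the constants, two earlier runs have to do, made at the catalyst charge of the new flasks but with different substrate charges.

| setting | north-east | south-east | alpha | zeta |
|---|---|---|---|---|
| substrate | 0.11 M | 0.080 M | 0.16 M | 0.16 M |
| reagent | 0.192 M | 0.192 M | 0.190 M | 0.230 M |
| catalyst | 22 mM | 22 mM | 22 mM | 22 mM |
| remark | run made earlier | run made earlier |  |  |
| time |  |  | 50 min | 50 min |

| run | time / min | substrate / % | target / % |
|---|---|---|---|
| north-east | 1.33 | 68.5 | 18.2 |
| north-east | 2.00 | 58.1 | 25.1 |
| north-east | 3.00 | 46.8 | 32.1 |
| north-east | 5.00 | 32.2 | 43.8 |
| north-east | 8.00 | 21.5 | 53.9 |
| north-east | 12.0 | 15.2 | 61.9 |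
| north-east | 20.0 | 8.7 | 72.0 |
| south-east | 1.33 | 68.1 | 18.9 |
| south-east | 2.00 | 58.0 | 24.5 |
| south-east | 3.00 | 46.7 | 34.1 |
| south-east | 5.00 | 33.2 | 44.9 |
| south-east | 8.00 | 21.7 | 57.1 |
| south-east | 12.0 | 14.4 | 65.6 |
| south-east | 20.0 | 8.2 | 76.9 |

(scatter of a reading: 0.5 percentage points)

- a reading or a percentage of target counts all its forms, free or not
- a reading of substrate is of its free form alone

- which of these there is most of at the end, counted by the substrate in it, alpha (substrate / target)
- which of these there is most of at the end, counted by the substrate in it, zeta (substrate / target)
- the largest of these amounts at the end, in percent of the substrate charged, alpha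
- the largest of these amounts at the end, in percent of the substrate charged, zeta

Two chemists read these runs differently. The first goes down the substrate columns: at 5.00 min the north-east run shows 32.2% and the south-east run 33.2%, although their substrate charges differ. So he takes the percent curve to be independent of the charges and expects alpha and zeta to end alike.

The second goes to the last target readings, at 20.0 min: 72.0% in north-east against 76.9% in south-east. That gap of 4.9 percentage points stands on a scatter of 0.5 points, so she wants a scale for reagent, with one equivalent as its zero.

Her scale is the reagent margin: the share of its own charge that reagent keeps once each substrate charged has become target at one reagent apiece, that is, reagent minus substrate, over reagent. For alpha it is 15.8%, with substrate the limiting reagent. For zeta it is 30.4%. The south-east run has a margin of 58.3% and the north-east run one of 42.7%, and at that last reading the south-east run showed more target than the north-east run. So she puts zeta ahead of alpha. The margin gives that order, not a yield.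

The forecast takes her side: target leads in alpha at 80%, and target leads in zeta at 88%. Its ground: “This fits roughly first order in remaining reagent, about one equivalent consumed”.

The flask bears her out. With all forms of target counted, alpha ends with target at 79.4% against 4.62% of substrate, and zeta with target at 84.9% against 3.04%, so zeta leads alpha by 5.5 points. The first view gets the long run: at 500 min alpha holds 98.8% of target and zeta 99.9%.

    substrate + target ⇌ idle adduct, settled at all times (K = 34.0 M⁻¹)
    substrate + reagent + catalyst → catalyst + target (k = 0.700 M⁻² s⁻¹)

In alpha at 50.0 min, the half-life of reagent by the catalysed step is 100 min, twice the 50 min of the run. Reagent there stands at 33% of its charge, above the margin of 15.8%, and reaches 16.8% at 500 min.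

Take the neighbour of alpha charged with 0.76 M of reagent: its margin is 78.9%. That flask at 50.0 min keeps 79% of its reagent, with 0.054% of the substrate free and 99.7% as target, all its forms counted.

The data were computed from invented constants, and the scatter is random.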